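The route is cut through ring C at C1–C12 and C10–C11 (labels: C1 quaternary C–O carbon, C9a=C9 enamine alkene, C10 CHEt, C11 CHOH, C12 ring-fusion CH of lactone D). The only unsaturation of ring C is the enamine C9=C9a, its neighbours are C1 and C10, and lactone D bridges C1 and C12. This is the retron of an intramolecular Diels–Alder reaction of a 2-amino-1-acyloxydiene (C1=C9a–C9=C10) with an ester-tethered (Z)-alkenylboronate (C12=C11), which closes rings C and D and sets four stereocentres at once. The precursor is the dienol ester of a 9-propyl-pyrroloazepin-1-one (lactone E attached) with (2S,3Z)-2-methyl-4-(pinacolboryl)but-3-enoic acid.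

Key step: step 17

Remark (labels): the core carries pyrrolo[1,2-a]azepine numbering C1–C9a; C10, C11, C12 complete ring C and C13 is the CHMe carbon of lactone D.
Remark (diene): the exocyclic group on C9 is a propylidene (=CH–CH2CH3); with ethyl trans to C9a it is (E).
Remark (acid): the acid must be (2S); because the ester carbon of the Roche ester becomes the alkenyl carbon and its CH2OH carbon the carboxyl, the (R)-ester is required (direct oxidation of the (S)-ester would pass through a configurationally unstable formyl ester).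
Remark (nitrogen): a free secondary amine next to lactone E can rearrange to a six-membered lactam, so nitrogen is alkylated by reductive amination from its salt and not by a bromo ketone under base.
Remark (end game): the last step deprotonates three sites (hydroxyl and both lactones); kinetic protonation inverts C13 and returns lactone E to its cis form.
Assumption: compounds 1, 4, 8, 9, 18 and 22 are taken as commercially available.

Step 1
Reactants: 1 methyl (2R,4R)-1-(tert-butoxycarbonyl)-4-hydroxypyrrolidine-2-carboxylate (N-Boc-cis-4-hydroxy-D-proline methyl ester)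
Product: 2 methyl (2R,4R)-1-(tert-butoxycarbonyl)-4-[(tert-butyldimethylsilyl)oxy]pyrrolidine-2-carboxylate
Conditions: TBSCl, imidazole, DMF, rt
Reagents that add atoms: tert-butyldimethylsilyl chloride, CC(C)(C)[Si](C)(C)Cl
Why: Imidazole-promoted silylation of the secondary alcohol masks the hydroxyl, which would otherwise consume hydride and close a bicyclic lactol onto the cis aldehyde made in step 2.

Step 2
Reactants: 2 silyl ether ester
Product: 3 tert-butyl (2R,4R)-4-[(tert-butyldimethylsilyl)oxy]-2-formylpyrrolidine-1-carboxylate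
Conditions: i-Bu2AlH, PhMe, −78 °C; MeOH, aq. potassium sodium tartrate
Reagents that add atoms: none
Why: Partial reduction of the ester at −78 °C stops at the aluminium hemiacetal and should give the N-Boc amino aldehyde, which keeps its configuration at low temperature and is used crude.

Step 3
Reactants: 3 aldehyde; 4 ethyl 2-(bromomethyl)prop-2-enoate
Product: 6 tert-butyl (2R,4R)-4-[(tert-butyldimethylsilyl)oxy]-2-[(2S)-4-methylidene-5-oxooxolan-2-yl]pyrrolidine-1-carboxylate, via hydroxy ester 5 (not isolated)
Conditions: Zn, THF/sat. aq. NH4Cl, 0 °C → rt; then PPTS, PhMe, 80 °C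
Reagents that add atoms: none
Why: Zinc-mediated Barbier allylation followed by acid-catalysed lactonisation should give the α-methylene-γ-butyrolactone, the allylzinc adding in the Felkin–Anh sense (anti to the carbamate nitrogen) to set the (S)-carbinol centre erythro to C3.

Step 4
Reactants: 6 α-methylene lactone
Product: 7 tert-butyl (2R,4R)-4-[(tert-butyldimethylsilyl)oxy]-2-[(2S,4S)-4-methyl-5-oxooxolan-2-yl]pyrrolidine-1-carboxylate
Conditions: H2 (1 atm), Pd/C, EtOAc, rt
Reagents that add atoms: none
Why: Heterogeneous hydrogenation should deliver hydrogen to the exocyclic alkene from the lactone face opposite the pyrrolidinyl group, giving the cis-disubstituted lactone with the (S)-methyl centre of lactone E.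

Step 5
Reactants: 8 hex-5-enoyl chloride; 9 propylmagnesium chloride
Product: 10 non-8-en-4-one
Conditions: Fe(acac)3 (3 mol%), THF, −78 °C
Reagents that add atoms: none
Why: Iron-catalysed acylation of the Grignard reagent by the acid chloride is faster than addition to the ketone that forms, and the terminal alkene is inert.

Step 6
Reactants: 10 non-8-en-4-one
Product: 12 5-oxooctanal, via ozonide 11 (not isolated)
Conditions: O3, CH2Cl2, −78 °C; PPh3, −78 °C → rt
Reagents that add atoms: ozone, [O-][O+]=O
Why: Ozonolysis with reductive work-up cleaves the terminal alkene to the aldehyde and leaves the ketone untouched.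

Step 7
Reactants: 7 Boc-protected lactone; 12 5-oxooctanal
Product: 14 (3S,5S)-5-[(2R,4R)-4-hydroxy-1-(5-oxooctyl)pyrrolidin-2-yl]-3-methyloxolan-2-one, via ammonium chloride 13 (not isolated)
Conditions: 4 M HCl, dioxane/H2O (10:1), rt; evaporate; then 12, NaBH(OAc)3, NaOAc, ClCH2CH2Cl, 0 °C → rt
Reagents that add atoms: none
Why: Acid removes the Boc and silyl groups and holds the amine as its salt so that it cannot acylate itself on lactone E, and direct reductive amination then alkylates nitrogen through the aldehyde-derived iminium ion while the ketone is left alone.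

Step 8
Reactants: 14 amino alcohol
Product: 15 (3S,5S)-3-methyl-5-[(2R)-4-oxo-1-(5-oxooctyl)pyrrolidin-2-yl]oxolan-2-one
Conditions: (COCl)2, DMSO, CH2Cl2, −78 °C; Et3N, −78 → 0 °C
Reagents that add atoms: none
Why: Swern oxidation converts the secondary alcohol into the ring ketone at low temperature and tolerates the tertiary amine, the side-chain ketone and the lactone.

Step 9
Reactants: 15 amino diketone
Product: 17 (3R)-3-[(2S,4S)-4-methyl-5-oxooxolan-2-yl]-9-propyl-2,3,5,6,7,8-hexahydro-1H-pyrrolo[1,2-a]azepin-1-one, via aldol adduct 16 (not isolated)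
Conditions: pyrrolidine (0.3 equiv), AcOH (0.3 equiv), PhMe, 4 Å MS, 80 °C
Reagents that add atoms: none
Why: In this amine-catalysed intramolecular aldol condensation the ring ketone reacts through the methylene between nitrogen and carbonyl, the only position from which a seven-membered ring can form, and dehydration into conjugation with nitrogen should pull the reversible addition through to the tetrasubstituted 2-amino enone.

Step 10
Reactants: 18 methyl (R)-3-hydroxy-2-methylpropanoate
Product: 19 methyl (R)-3-[(tert-butyldimethylsilyl)oxy]-2-methylpropanoate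
Conditions: TBSCl, imidazole, CH2Cl2, rt
Reagents that add atoms: tert-butyldimethylsilyl chloride, CC(C)(C)[Si](C)(C)Cl
Why: Silylation of the primary alcohol protects the carbon that will later become the carboxyl group.

Step 11
Reactants: 19 silyl ether ester
Product: 20 (R)-3-[(tert-butyldimethylsilyl)oxy]-2-methylpropanal
Conditions: i-Bu2AlH, CH2Cl2, −78 °C; MeOH, aq. potassium sodium tartrate
Reagents that add atoms: none
Why: Partial ester reduction at −78 °C should give the α-methyl aldehyde, which is used at once so that its stereocentre does not epimerise.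

Step 12
Reactants: 20 aldehyde
Product: 21 (S)-tert-butyldimethyl[(2-methylbut-3-yn-1-yl)oxy]silane
Conditions: dimethyl (1-diazo-2-oxopropyl)phosphonate, K2CO3, MeOH, 0 °C → rt
Reagents that add atoms: dimethyl (1-diazo-2-oxopropyl)phosphonate, COP(=O)(OC)C(=[N+]=[N-])C(C)=O
Why: The Ohira–Bestmann variant of the Seyferth–Gilbert homologation turns the aldehyde into the terminal alkyne under mild carbonate conditions that leave the adjacent stereocentre intact (the descriptor changes only through the priority rules).

Step 13
Reactants: 21 alkyne; 22 pinacolborane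
Product: 23 tert-butyldimethyl{[(2S,3Z)-2-methyl-4-(4,4,5,5-tetramethyl-1,3,2-dioxaborolan-2-yl)but-3-en-1-yl]oxy}silane
Conditions: [Rh(cod)Cl]2 (1.5 mol%), P(i-Pr)3, Et3N, cyclohexane, rt
Reagents that add atoms: none
Why: Rhodium-catalysed formal trans-hydroboration of the terminal alkyne through a rhodium vinylidene places boron at the terminus and should give the (Z)-alkenylboronate without involving the stereocentre.

Step 14
Reactants: 23 silyl ether
Product: 24 (2S,3Z)-2-methyl-4-(4,4,5,5-tetramethyl-1,3,2-dioxaborolan-2-yl)but-3-en-1-ol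
Conditions: camphorsulfonic acid (10 mol%), MeOH/CH2Cl2, 0 °C
Reagents that add atoms: none
Why: Acid-catalysed methanolysis cleaves the primary silyl ether under conditions to which the pinacol boronate and the (Z)-alkene are stable.

Step 15
Reactants: 24 alcohol
Product: 26 (2S,3Z)-2-methyl-4-(4,4,5,5-tetramethyl-1,3,2-dioxaborolan-2-yl)but-3-enoic acid, via aldehyde 25 (not isolated)
Conditions: TEMPO (20 mol%), PhI(OAc)2, MeCN/pH 7 buffer, 0 °C → rt
Reagents that add atoms: water, O
Why: Oxoammonium-mediated oxidation takes the primary alcohol through the aldehyde hydrate to the acid under near-neutral conditions that should spare the alkenylboronate and the α-stereocentre of the β,γ-unsaturated aldehyde.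

Step 16
Reactants: 17 amino enone; 26 boryl butenoic acid
Product: 29 (3R,9E)-3-[(2S,4S)-4-methyl-5-oxooxolan-2-yl]-9-propylidene-2,3,6,7,8,9-hexahydro-5H-pyrrolo[1,2-a]azepin-1-yl (2S,3Z)-2-methyl-4-(4,4,5,5-tetramethyl-1,3,2-dioxaborolan-2-yl)but-3-enoate, via acid chloride 27 (not isolated), via potassium dienolate 28 (not isolated)
Conditions: 26, 1-chloro-N,N,2-trimethylprop-1-en-1-amine, CH2Cl2, 0 °C; separately 17, KN(SiMe3)2 (0.98 equiv), THF, −78 → 0 °C; then dienolate added to the acid chloride, THF/DMPU, −78 °C
Reagents that add atoms: none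
Why: Under equilibrating conditions the potassium base should give the extended dienolate by loss of a propyl α-hydrogen held syn to the carbonyl (as with pulegone-type alkylidene ketones), with ethyl turned outward (E) away from the enolate oxygen, and the hard acid chloride, made under neutral conditions, should then acylate on oxygen at −78 °C before the acid α-centre can be lost.

Step 17
Reactants: 29 dienol ester
Product: 30 cycloadduct: the target skeleton with pinacolboryl at C11 in place of hydroxyl (same orientation) and the C13 methyl group epimeric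
Conditions: PhMe (0.005 M), BHT (5 mol%), 120 °C, sealed tube, base-washed glassware
Reagents that add atoms: none
Why: Proposed new method: a concerted but asynchronous thermal [4+2] cycloaddition of normal electron demand is expected, the HOMO of the 2-amino-1-acyloxydiene (largest coefficient at C1, raised by the enamine nitrogen on C9a) pairing with the LUMO of the alkenylboronate (largest at C12, β to the vacant boron p orbital), so that C1–C12 and C10–C11 form; the closest known reaction types are Diels–Alder reactions of 2-aminodienes, intramolecular Diels–Alder reactions of (Z)-dienes that give cis-fused bicycles, and cycloadditions of alkenylboronate dienophiles. Ring D closes in the type 1 intramolecular mode through the three-atom O–C(=O)–C13 tether, which hangs from the inside position of the ring-locked s-cis diene and can therefore only reach C12 from the same side as oxygen, giving the cis-fused γ-lactone, while ring C closes as the cyclohexene of the cycloadduct with the new C9=C9a enamine bond. The C1/C12 relation is set by this tether, C11 (boron) is cis to the C12–C13 bond because addition to the (Z)-alkene is suprafacial, and C10 (ethyl) is trans to boron because the (E)-propylidene carries ethyl on the outside of the diene. The selectivity that is needed is between the two diene faces, since the desired face is the one syn to the C3 substituent; it is secured by the (S)-methyl centre C13, where 1,3-allylic strain with the cis pinacolboryl group keeps the C13–H bond eclipsed with the alkene and the methyl group turned away from the diene in only one of the two face-diastereomeric transition states. Regiochemistry is enforced by the tether and matched by the polarisation of both partners. High dilution, a radical inhibitor and acid-free glassware guard the enamine-type dienol ester against intermolecular reaction, polymerisation and protonation.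

Step 18
Reactants: 30 cycloadduct
Product: 32 hydroxy lactone (the C13 epimer of the target), via borate ester 31 (not isolated)
Conditions: Me3NO (anhydrous, 3 equiv), THF, 60 °C; aq. NaHCO3 work-up
Reagents that add atoms: trimethylamine N-oxide, C[N+](C)(C)[O-]
Why: In this amine N-oxide oxidation of the organoboron compound, C11 migrates from boron to oxygen with retention, the mild oxidant leaves the electron-rich enamine and both lactones untouched, and the resulting borate hydrolyses on work-up.

Step 19
Reactants: 32 hydroxy lactone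
Product: 34 CNP0154902.3 (target), via trilithium salt 33 (not isolated)
Conditions: 32 added to LiN(i-Pr)2 (3.5 equiv), THF, −78 °C; then AcOH in THF, −78 °C
Reagents that add atoms: none
Why: The amide base removes the hydroxyl proton and the α-protons of both lactones, and kinetic protonation of the enolates should then deliver hydrogen to the convex face of lactone D (opposite C11), which inverts C13, and to lactone E opposite its ring substituent, which restores the cis (S)-methyl centre (epimerisation by enolate protonation).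

Compound list
1 | methyl (2R,4R)-1-(tert-butoxycarbonyl)-4-hydroxypyrrolidine-2-carboxylate | COC(=O)[C@H]1C[C@@H](O)CN1C(=O)OC(C)(C)C | starting material
2 | methyl (2R,4R)-1-(tert-butoxycarbonyl)-4-[(tert-butyldimethylsilyl)oxy]pyrrolidine-2-carboxylate | COC(=O)[C@H]1C[C@@H](O[Si](C)(C)C(C)(C)C)CN1C(=O)OC(C)(C)C | intermediate
3 | tert-butyl (2R,4R)-4-[(tert-butyldimethylsilyl)oxy]-2-formylpyrrolidine-1-carboxylate | O=C[C@H]1C[C@@H](O[Si](C)(C)C(C)(C)C)CN1C(=O)OC(C)(C)C | intermediate
4 | ethyl 2-(bromomethyl)prop-2-enoate | CCOC(=O)C(=C)CBr | starting material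
5 | ethyl (4S)-4-hydroxy-2-methylidene-4-[(2R,4R)-1-Boc-4-(tert-butyldimethylsilyloxy)pyrrolidin-2-yl]butanoate | O[C@@H](CC(=C)C(=O)OCC)[C@H]1C[C@@H](O[Si](C)(C)C(C)(C)C)CN1C(=O)OC(C)(C)C | intermediate (not isolated)
6 | tert-butyl (2R,4R)-4-[(tert-butyldimethylsilyl)oxy]-2-[(2S)-4-methylidene-5-oxooxolan-2-yl]pyrrolidine-1-carboxylate | O=C1O[C@@H](CC1=C)[C@H]2C[C@@H](O[Si](C)(C)C(C)(C)C)CN2C(=O)OC(C)(C)C | intermediate
7 | tert-butyl (2R,4R)-4-[(tert-butyldimethylsilyl)oxy]-2-[(2S,4S)-4-methyl-5-oxooxolan-2-yl]pyrrolidine-1-carboxylate | O=C1O[C@@H](C[C@@H]1C)[C@H]2C[C@@H](O[Si](C)(C)C(C)(C)C)CN2C(=O)OC(C)(C)C | intermediate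
8 | hex-5-enoyl chloride | C=CCCCC(=O)Cl | starting material
9 | propylmagnesium chloride | CCC[Mg]Cl | starting material
10 | non-8-en-4-one | CCCC(=O)CCCC=C | intermediate
11 | 3-(4-oxoheptyl)-1,2,4-trioxolane (ozonide) | CCCC(=O)CCCC1OCOO1 | intermediate (not isolated)
12 | 5-oxooctanal | CCCC(=O)CCCC=O | intermediate
13 | (3S,5S)-5-[(2R,4R)-4-hydroxypyrrolidin-2-yl]-3-methyloxolan-2-one hydrochloride | O=C1O[C@@H](C[C@@H]1C)[C@H]2C[C@@H](O)CN2.Cl | intermediate (not isolated)
14 | (3S,5S)-5-[(2R,4R)-4-hydroxy-1-(5-oxooctyl)pyrrolidin-2-yl]-3-methyloxolan-2-one | O=C1O[C@@H](C[C@@H]1C)[C@H]2C[C@@H](O)CN2CCCCC(=O)CCC | intermediate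
15 | (3S,5S)-3-methyl-5-[(2R)-4-oxo-1-(5-oxooctyl)pyrrolidin-2-yl]oxolan-2-one | O=C1O[C@@H](C[C@@H]1C)[C@H]2CC(=O)CN2CCCCC(=O)CCC | intermediate
16 | (3R)-9-hydroxy-3-[(2S,4S)-4-methyl-5-oxooxolan-2-yl]-9-propyloctahydro-1H-pyrrolo[1,2-a]azepin-1-one (C9 and C9a not defined) | O=C1O[C@@H](C[C@@H]1C)[C@H]2CC(=O)C3N2CCCCC3(O)CCC | intermediate (not isolated)
17 | (3R)-3-[(2S,4S)-4-methyl-5-oxooxolan-2-yl]-9-propyl-2,3,5,6,7,8-hexahydro-1H-pyrrolo[1,2-a]azepin-1-one | CCCC1=C2C(=O)C[C@H]([C@@H]3C[C@H](C)C(=O)O3)N2CCCC1 | intermediate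
18 | methyl (R)-3-hydroxy-2-methylpropanoate | COC(=O)[C@H](C)CO | starting material
19 | methyl (R)-3-[(tert-butyldimethylsilyl)oxy]-2-methylpropanoate | COC(=O)[C@H](C)CO[Si](C)(C)C(C)(C)C | intermediate
20 | (R)-3-[(tert-butyldimethylsilyl)oxy]-2-methylpropanal | O=C[C@H](C)CO[Si](C)(C)C(C)(C)C | intermediate
21 | (S)-tert-butyldimethyl[(2-methylbut-3-yn-1-yl)oxy]silane | C#C[C@H](C)CO[Si](C)(C)C(C)(C)C | intermediate
22 | pinacolborane (4,4,5,5-tetramethyl-1,3,2-dioxaborolane) | [BH]1OC(C)(C)C(C)(C)O1 | starting material
23 | tert-butyldimethyl{[(2S,3Z)-2-methyl-4-(4,4,5,5-tetramethyl-1,3,2-dioxaborolan-2-yl)but-3-en-1-yl]oxy}silane | CC(C)(C)[Si](C)(C)OC[C@@H](C)/C=C\B1OC(C)(C)C(C)(C)O1 | intermediate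
24 | (2S,3Z)-2-methyl-4-(4,4,5,5-tetramethyl-1,3,2-dioxaborolan-2-yl)but-3-en-1-ol | OC[C@@H](C)/C=C\B1OC(C)(C)C(C)(C)O1 | intermediate
25 | (2S,3Z)-2-methyl-4-(4,4,5,5-tetramethyl-1,3,2-dioxaborolan-2-yl)but-3-enal | O=C[C@@H](C)/C=C\B1OC(C)(C)C(C)(C)O1 | intermediate (not isolated)
26 | (2S,3Z)-2-methyl-4-(4,4,5,5-tetramethyl-1,3,2-dioxaborolan-2-yl)but-3-enoic acid | OC(=O)[C@@H](C)/C=C\B1OC(C)(C)C(C)(C)O1 | intermediate
27 | (2S,3Z)-2-methyl-4-(4,4,5,5-tetramethyl-1,3,2-dioxaborolan-2-yl)but-3-enoyl chloride | ClC(=O)[C@@H](C)/C=C\B1OC(C)(C)C(C)(C)O1 | intermediate (not isolated)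
28 | potassium (3R,9E)-3-[(2S,4S)-4-methyl-5-oxooxolan-2-yl]-9-propylidene-2,3,6,7,8,9-hexahydro-5H-pyrrolo[1,2-a]azepin-1-olate | [K+].CC/C=C1\CCCCN2C1=C([O-])C[C@@H]2[C@@H]2C[C@H](C)C(=O)O2 | intermediate (not isolated)
29 | (3R,9E)-3-[(2S,4S)-4-methyl-5-oxooxolan-2-yl]-9-propylidene-2,3,6,7,8,9-hexahydro-5H-pyrrolo[1,2-a]azepin-1-yl (2S,3Z)-2-methyl-4-(4,4,5,5-tetramethyl-1,3,2-dioxaborolan-2-yl)but-3-enoate | CC/C=C1\CCCCN2C1=C(OC(=O)[C@@H](C)/C=C\B3OC(C)(C)C(C)(C)O3)C[C@@H]2[C@@H]2C[C@H](C)C(=O)O2 | intermediate (key-step precursor)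
30 | cycloadduct: target skeleton with C11 pinacolboryl (oriented as the target hydroxyl) and epimeric C13 methyl | CC[C@H]1C2=C3N(CCCC2)[C@@H]([C@@H]2C[C@H](C)C(=O)O2)C[C@]32OC(=O)[C@@H](C)[C@@H]2[C@@H]1B1OC(C)(C)C(C)(C)O1 | intermediate (key-step product)
31 | C11–O–B(pinacolato) borate ester of 32 | CC[C@H]1C2=C3N(CCCC2)[C@@H]([C@@H]2C[C@H](C)C(=O)O2)C[C@]32OC(=O)[C@@H](C)[C@@H]2[C@@H]1OB1OC(C)(C)C(C)(C)O1 | intermediate (not isolated)
32 | hydroxy lactone, C13 epimer of the target | CC[C@H]1C2=C3N(CCCC2)[C@@H]([C@@H]2C[C@H](C)C(=O)O2)C[C@]32OC(=O)[C@@H](C)[C@@H]2[C@@H]1O | intermediate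
33 | trilithium C11-alkoxide bis(lactone enolate) of 32 | [Li+].[Li+].[Li+].CC[C@H]1C2=C3N(CCCC2)[C@@H]([C@@H]2CC(C)=C([O-])O2)C[C@]32OC([O-])=C(C)[C@@H]2[C@@H]1[O-] | intermediate (not isolated)
34 | CNP0154902.3 | CC[C@H]1C2=C3N(CCCC2)[C@@H]([C@@H]2C[C@H](C)C(=O)O2)C[C@]32OC(=O)[C@H](C)[C@@H]2[C@@H]1O | target

Total steps: 19. Longest linear sequence: 11 steps (steps 1–4, 7–9, 16–19, from 1).

Steps most likely to fail

Step 17 (proposed new method). The weakly activated alkenylboronate may react too slowly, so that the heat- and acid-sensitive dienol ester decomposes first, or addition to the diene face anti to the C3 substituent may compete if the tether control is too small. The fallback builds rings C and D stepwise by known reactions, setting out from enone 17 and coming back at hydroxy lactone 32. Enone 17 is silylated (TBSOTf, Et3N, CH2Cl2, equilibrating) to the tert-butyldimethylsilyl dienol ether F1. A vinylogous Mukaiyama aldol reaction of F1 with commercial ethyl (E)-2-methyl-4-oxobut-2-enoate (BF3·OEt2, CH2Cl2, −78 °C) would form C10–C11 at the γ-carbon and bring in the C11 hydroxyl, giving the γ-hydroxy enoate F2 after separation of diastereomers. SmI2 (THF, t-BuOH, −78 °C → rt) would then couple the C1 ketyl with the β-carbon of the enoate (ketyl–olefin reductive cyclisation), and the samarium alkoxide would lactonise, forming C1–C12 and lactone D. This returns to 32, whose C13 centre is in any case reset in step 19.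

Step 16. Enolisation may take place at C2 instead of the propyl group, acylation may occur at carbon, or the acid α-centre may epimerise through a ketene. The fallback forms the enol ester without a free enolate, setting out from 17 and 26 and coming back at 29. Thermodynamic silylation of 17 (Me3SiCl, NaI, Et3N, MeCN) gives the trimethylsilyl dienol ether F3, from which any cross-conjugated isomer is removed. Acid 26 is converted with cyanuric fluoride and pyridine (CH2Cl2, −10 °C) into the acyl fluoride F4. F3 and F4 with catalytic Bu4N[Ph3SiF2] in THF should undergo the fluoride-catalysed silyl-to-acyl exchange on oxygen, which is regiospecific and base-free, to give 29.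

Step 9. The seven-membered ketone–ketone aldol may stall at the reversible addition stage or give way to intermolecular condensation. The fallback closes the ring on an aldehyde and adds the propyl group afterwards, setting out from 7 (through salt 13) and coming back at 17. Reductive amination of 13 with 5,5-dimethoxypentanal F5 (from cyclopentene by ozonolysis in MeOH with TsOH, then Me2S) gives the acetal amino alcohol F6, and Swern oxidation gives the keto acetal F7. Aqueous acid unmasks the keto aldehyde F8, which under piperidinium acetate should close by aldol condensation to the 9-unsubstituted amino enone F9. N-Bromosuccinimide brominates the nucleophilic enamine carbon C9 to the bromo enone F10, and Negishi coupling with n-PrZnBr (Pd(dppf)Cl2, THF) returns to 17.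

Further compounds
F1 | step 17 | (3R,9E)-1-[(tert-butyldimethylsilyl)oxy]-3-[(2S,4S)-4-methyl-5-oxooxolan-2-yl]-9-propylidene-2,3,6,7,8,9-hexahydro-5H-pyrrolo[1,2-a]azepine | CC/C=C1\CCCCN2C1=C(O[Si](C)(C)C(C)(C)C)C[C@@H]2[C@@H]2C[C@H](C)C(=O)O2
F2 | step 17 | ethyl (E)-4-hydroxy-2-methyl-5-[(3R)-3-((2S,4S)-4-methyl-5-oxooxolan-2-yl)-1-oxo-2,3,5,6,7,8-hexahydro-1H-pyrrolo[1,2-a]azepin-9-yl]hept-2-enoate with C10 and C11 configured as in the target | CC[C@H]([C@@H](O)/C=C(\C)C(=O)OCC)C1=C2C(=O)C[C@H]([C@@H]3C[C@H](C)C(=O)O3)N2CCCC1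
F3 | step 16 | (3R,9E)-3-[(2S,4S)-4-methyl-5-oxooxolan-2-yl]-9-propylidene-1-[(trimethylsilyl)oxy]-2,3,6,7,8,9-hexahydro-5H-pyrrolo[1,2-a]azepine | CC/C=C1\CCCCN2C1=C(O[Si](C)(C)C)C[C@@H]2[C@@H]2C[C@H](C)C(=O)O2
F4 | step 16 | (2S,3Z)-2-methyl-4-(4,4,5,5-tetramethyl-1,3,2-dioxaborolan-2-yl)but-3-enoyl fluoride | FC(=O)[C@@H](C)/C=C\B1OC(C)(C)C(C)(C)O1
F5 | step 9 | 5,5-dimethoxypentanal | COC(CCCC=O)OC
F6 | step 9 | (3S,5S)-5-[(2R,4R)-1-(5,5-dimethoxypentyl)-4-hydroxypyrrolidin-2-yl]-3-methyloxolan-2-one | O=C1O[C@@H](C[C@@H]1C)[C@H]2C[C@@H](O)CN2CCCCC(OC)OC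
F7 | step 9 | (3S,5S)-5-[(2R)-1-(5,5-dimethoxypentyl)-4-oxopyrrolidin-2-yl]-3-methyloxolan-2-one | O=C1O[C@@H](C[C@@H]1C)[C@H]2CC(=O)CN2CCCCC(OC)OC
F8 | step 9 | 5-{(2R)-2-[(2S,4S)-4-methyl-5-oxooxolan-2-yl]-4-oxopyrrolidin-1-yl}pentanal | O=C1O[C@@H](C[C@@H]1C)[C@H]2CC(=O)CN2CCCCC=O
F9 | step 9 | (3R)-3-[(2S,4S)-4-methyl-5-oxooxolan-2-yl]-2,3,5,6,7,8-hexahydro-1H-pyrrolo[1,2-a]azepin-1-one | C1=C2C(=O)C[C@H]([C@@H]3C[C@H](C)C(=O)O3)N2CCCC1
F10 | step 9 | (3R)-9-bromo-3-[(2S,4S)-4-methyl-5-oxooxolan-2-yl]-2,3,5,6,7,8-hexahydro-1H-pyrrolo[1,2-a]azepin-1-one | BrC1=C2C(=O)C[C@H]([C@@H]3C[C@H](C)C(=O)O3)N2CCCC1
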